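## Retrosynthetic overview

- Target 32 ⇐ 31 ⇐ 30 ⇐ 28: after the fragment union only CH2 insertion/oxidation at boron, O‑acetylation and one global deprotection remain.
- Key disconnection: the bond between tetralin carbon C8 and side‑chain carbon C2′, made late by lithiation–borylation of benzylic boronate 17 (fragment 1, aromatic half) with the lithiated benzoate from 25 (fragment 2, side‑chain half).
- 17 ⇐ hydroboration of dihydronaphthalene 16 ⇐ bromotetralone 12 ⇐ tetralone 11 ⇐ acid 10 ⇐ catechol 1 (ortho‑lithiation, Wittig, asymmetric hydrogenation).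
- 25 ⇐ (R)‑Roche ester 18, which carries the remote methyl stereocentre, by allylation and hydroboration.
- Rings: only one ring is built. The carbocycle (ring B) is closed onto the catechol‑derived benzene ring (ring A) by Friedel–Crafts acylation (10 → 11).

Assumption: (R)‑Roche ester and (+)‑sparteine are bought as single enantiomers, and a sequence run in one flask through a non‑isolated intermediate is counted as one step.

## Route

**Fragment 1 (aromatic half)**

Step 1
Reactants: 1 catechol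
Product: 2 1,2-dimethoxybenzene
Conditions: MeI (2.5 equiv), K2CO3, acetone, reflux
Reagents that add atoms: iodomethane, CI
Why: Williamson ether synthesis; the methyl ethers protect the catechol and later direct the ortho‑lithiation.

Step 2
Reactants: 2 1,2-dimethoxybenzene; 3 N-methoxy-N-methylacetamide
Product: 5 1-(2,3-dimethoxyphenyl)ethan-1-one, via aryllithium 4 (not isolated)
Conditions: n-BuLi, TMEDA, Et2O, 0 °C → rt; then 3, −78 → 0 °C; H2O
Reagents that add atoms: none
Why: Directed ortho‑metalation next to a methoxy group followed by Weinreb ketone synthesis; the chelated tetrahedral adduct prevents over‑addition.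

Step 3
Reactants: 6 3-bromopropanoic acid
Product: 7 (2-carboxyethyl)triphenylphosphonium bromide
Conditions: PPh3, MeCN, reflux
Reagents that add atoms: triphenylphosphine, c1ccc(cc1)P(c1ccccc1)c1ccccc1
Why: SN2 quaternisation of the phosphine by the primary bromide gives the Wittig salt.

Step 4
Reactants: 5 1-(2,3-dimethoxyphenyl)ethan-1-one; 7 (2-carboxyethyl)triphenylphosphonium bromide
Product: 9 (E)-4-(2,3-dimethoxyphenyl)pent-3-enoic acid, via ylide 8 (not isolated)
Conditions: NaN(SiMe3)2 (2.2 equiv), THF, 0 °C → reflux; aq. HCl; E isomer purified by crystallisation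
Reagents that add atoms: none
Why: Wittig olefination of the aryl methyl ketone by the carboxylate ylide gives the β,γ‑unsaturated acid, and the E isomer (aryl trans to the CH2CO2H arm) is the one carried on.

Step 5
Reactants: 9 (E)-4-(2,3-dimethoxyphenyl)pent-3-enoic acid
Product: 10 (R)-4-(2,3-dimethoxyphenyl)pentanoic acid
Conditions: H2 (6 atm), [Ir(cod)(L)]BArF (0.5 mol%, L = (Sa,S)-SIPHOX spiro phosphine–oxazoline), Cs2CO3 (0.5 equiv), MeOH, rt
Reagents that add atoms: none
Why: Carboxylate‑directed iridium‑catalysed asymmetric hydrogenation of the trisubstituted alkene; the chiral P,N ligand selects the alkene face and sets the benzylic methyl stereocentre as (R) (the antipodal ligand gives the S acid).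

Step 6
Reactants: 10 (R)-4-(2,3-dimethoxyphenyl)pentanoic acid
Product: 11 (R)-5,6-dimethoxy-4-methyl-3,4-dihydronaphthalen-1(2H)-one
Conditions: P2O5/MeSO3H (1:10 w/w), 25 → 50 °C
Reagents that add atoms: none
Why: Intramolecular Friedel–Crafts acylation closes ring B at the only free ortho position, which is para to a methoxy group; the stereocentre is not involved.

Step 7
Reactants: 11 (R)-5,6-dimethoxy-4-methyl-3,4-dihydronaphthalen-1(2H)-one
Product: 12 (R)-7-bromo-5,6-dimethoxy-4-methyl-3,4-dihydronaphthalen-1(2H)-one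
Conditions: NBS (1.05 equiv), MeCN, 0 °C → rt, dark
Reagents that add atoms: N-bromosuccinimide, O=C1CCC(=O)N1Br
Why: Electrophilic aromatic bromination ortho to the coplanar C6 methoxy group and meta to the acyl carbon; C8 is ortho to the deactivating ketone and para only to the twisted C5 methoxy group.

Step 8
Reactants: 12 (R)-7-bromo-5,6-dimethoxy-4-methyl-3,4-dihydronaphthalen-1(2H)-one
Product: 14 (R)-6-bromo-7,8-dimethoxy-1-methyl-1,2-dihydronaphthalene, via bromotetralol 13 (not isolated)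
Conditions: NaBH4, MeOH/THF, 0 °C; quench, swap solvent to toluene; p-TsOH·H2O (5 mol%), 80 °C
Reagents that add atoms: none
Why: Carbonyl reduction followed by E1 dehydration through the para‑methoxy‑stabilised benzylic cation; both alcohol epimers converge on the styrene and the methyl stereocentre is untouched.

Step 9
Reactants: 14 (R)-6-bromo-7,8-dimethoxy-1-methyl-1,2-dihydronaphthalene
Product: 16 tert-butyl (R)-3,4-dimethoxy-5-methyl-5,6-dihydronaphthalene-2-carboxylate, via aryllithium 15 (not isolated)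
Conditions: n-BuLi (1.05 equiv), THF, −78 °C, 10 min; cannulate into Boc2O (2 equiv), THF, −78 °C → rt
Reagents that add atoms: di-tert-butyl dicarbonate, CC(C)(C)OC(=O)OC(=O)OC(C)(C)C
Why: Bromine–lithium exchange is far faster than any reaction of n-BuLi at the styrene, and acylation of the aryllithium by Boc2O (inverse addition) gives the hindered tert‑butyl ester directly.

Step 10
Reactants: 16 tert-butyl (R)-3,4-dimethoxy-5-methyl-5,6-dihydronaphthalene-2-carboxylate
Product: 17 tert-butyl (5R,8R)-3,4-dimethoxy-5-methyl-8-(4,4,5,5-tetramethyl-1,3,2-dioxaborolan-2-yl)-5,6,7,8-tetrahydronaphthalene-2-carboxylate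
Conditions: CuCl (3 mol%), NaOt-Bu (6 mol%), (S)-DTBM-SEGPHOS (3.3 mol%), HBpin (1.3 equiv), toluene, rt
Reagents that add atoms: pinacolborane, CC1(C)OBOC1(C)C
Why: Copper hydride‑catalysed Markovnikov hydroboration of the cyclic styrene. Syn H–Cu addition places copper on the benzylic carbon on the face anti to the pseudoaxial C5 methyl group (the ligand antipode is the one matched to this bias). Cu→B exchange with retention then gives the trans (5R,8R) boronate.

**Fragment 2 (side‑chain half)**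

Step 11
Reactants: 18 methyl (R)-3-hydroxy-2-methylpropanoate
Product: 19 methyl (R)-3-[(tert-butyldimethylsilyl)oxy]-2-methylpropanoate
Conditions: TBSCl, imidazole, DMF, rt
Reagents that add atoms: tert-butyldimethylsilyl chloride, CC(C)(C)[Si](C)(C)Cl
Why: Silyl ether formation protects the hydroxyl that ends up as the free primary alcohol of the target.

Step 12
Reactants: 19 methyl (R)-3-[(tert-butyldimethylsilyl)oxy]-2-methylpropanoate
Product: 20 (S)-3-[(tert-butyldimethylsilyl)oxy]-2-methylpropan-1-ol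
Conditions: i-Bu2AlH (2.2 equiv), CH2Cl2, −78 → 0 °C
Reagents that add atoms: none
Why: Hydride reduction of the ester to the primary alcohol; the stereocentre is not epimerised (the descriptor changes only through CIP priorities).

Step 13
Reactants: 20 (S)-3-[(tert-butyldimethylsilyl)oxy]-2-methylpropan-1-ol
Product: 21 (R)-tert-butyl(3-iodo-2-methylpropoxy)dimethylsilane
Conditions: I2, PPh3, imidazole, CH2Cl2, 0 °C → rt
Reagents that add atoms: iodine, II
Why: Appel‑type iodination (SN2 on the alkoxyphosphonium ion) at the primary carbon leaves the adjacent stereocentre intact.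

Step 14
Reactants: 21 (R)-tert-butyl(3-iodo-2-methylpropoxy)dimethylsilane
Product: 22 (S)-tert-butyldimethyl[(2-methylhex-5-en-1-yl)oxy]silane
Conditions: allylMgBr (2 equiv), CuI (10 mol%), THF, −30 °C → rt
Reagents that add atoms: allylmagnesium bromide, C=CC[Mg]Br
Why: Copper‑catalysed sp3–sp3 cross‑coupling of the Grignard reagent with the primary iodide extends the chain by three carbons.

Step 15
Reactants: 22 (S)-tert-butyldimethyl[(2-methylhex-5-en-1-yl)oxy]silane
Product: 24 (S)-6-[(tert-butyldimethylsilyl)oxy]-5-methylhexan-1-ol, via alkylborane 23 (not isolated)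
Conditions: 9-BBN-H, THF, 0 °C → rt; then NaOH, H2O2, 0 °C → rt
Reagents that add atoms: hydrogen peroxide, OO
Why: Anti‑Markovnikov hydroboration–oxidation of the terminal alkene gives the primary alcohol.

Step 16
Reactants: 24 (S)-6-[(tert-butyldimethylsilyl)oxy]-5-methylhexan-1-ol
Product: 25 (S)-6-[(tert-butyldimethylsilyl)oxy]-5-methylhexyl 2,4,6-triisopropylbenzoate
Conditions: 2,4,6-iPr3C6H2COCl, Et3N, DMAP (cat.), CH2Cl2, reflux
Reagents that add atoms: 2,4,6-triisopropylbenzoyl chloride, CC(C)c1cc(C(C)C)c(C(Cl)=O)c(C(C)C)c1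
Why: Acylation gives the hindered benzoate, which directs α‑lithiation and later serves as the leaving group.

**Fragment union and end game**

Step 17
Reactants: 25 (S)-6-[(tert-butyldimethylsilyl)oxy]-5-methylhexyl 2,4,6-triisopropylbenzoate; 17 tert-butyl (5R,8R)-3,4-dimethoxy-5-methyl-8-(pinacolboryl)-5,6,7,8-tetrahydronaphthalene-2-carboxylate
Product: 28 tert-butyl (5R,8S)-8-[(1S,5S)-6-[(tert-butyldimethylsilyl)oxy]-5-methyl-1-(4,4,5,5-tetramethyl-1,3,2-dioxaborolan-2-yl)hexyl]-3,4-dimethoxy-5-methyl-5,6,7,8-tetrahydronaphthalene-2-carboxylate, via lithiated benzoate 26 (not isolated), via boronate complex 27 (not isolated)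
Conditions: 25 (1.4 equiv), (+)-sparteine (1.4 equiv), s-BuLi (1.3 equiv), Et2O, −78 °C, 5 h; 17 (1.0 equiv), −78 °C, 2 h; then 35 °C, 12 h
Reagents that add atoms: none
Why: Hoppe–Aggarwal lithiation–borylation (1,2‑metallate rearrangement). (+)-Sparteine‑directed removal of the pro‑R proton gives a configurationally stable carbenoid that fixes the new side‑chain stereocentre as (S) by reagent control. The carbenoid adds to boron with retention, and the benzylic ring carbon migrates with retention while the benzoate leaves with inversion, so the ring stereocentre is carried over unchanged (trans to the methyl group).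

Step 18
Reactants: 28 the secondary boronic ester from step 17
Product: 30 tert-butyl (5R,8S)-8-[(2S,6S)-7-[(tert-butyldimethylsilyl)oxy]-1-hydroxy-6-methylheptan-2-yl]-3,4-dimethoxy-5-methyl-5,6,7,8-tetrahydronaphthalene-2-carboxylate, via homologated boronate 29 (not isolated)
Conditions: BrCH2Cl (3 equiv), n-BuLi (2.5 equiv), THF, −78 °C → rt; then NaOH, H2O2, 0 °C → rt
Reagents that add atoms: bromochloromethane, ClCBr; hydrogen peroxide, OO
Why: Matteson one‑carbon homologation (ClCH2Li, 1,2‑migration with retention at the stereocentre) followed by stereoretentive C–B oxidation; the carbenoid has decomposed before the migrated product forms, so only one CH2 is inserted.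

Step 19
Reactants: 30 the primary alcohol from step 18
Product: 31 tert-butyl (5R,8S)-8-[(2S,6S)-1-acetoxy-7-[(tert-butyldimethylsilyl)oxy]-6-methylheptan-2-yl]-3,4-dimethoxy-5-methyl-5,6,7,8-tetrahydronaphthalene-2-carboxylate
Conditions: Ac2O, pyridine, DMAP (cat.), CH2Cl2, 0 °C → rt
Reagents that add atoms: acetic anhydride, CC(=O)OC(C)=O
Why: Nucleophile‑catalysed O‑acylation of the only free hydroxyl; the other primary alcohol is still silylated, so the acetate is placed unambiguously.

Step 20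
Reactants: 31 the acetate from step 19
Product: 32 (5R,8S)-8-[(2S,6S)-1-acetoxy-7-hydroxy-6-methylheptan-2-yl]-3,4-dihydroxy-5-methyl-5,6,7,8-tetrahydronaphthalene-2-carboxylic acid (target)
Conditions: BBr3 (8 equiv), CH2Cl2, −78 → 0 °C; then H2O, 0 °C
Reagents that add atoms: none
Why: Lewis‑acid ether cleavage removes both aryl methyl ethers (helped by cyclic catechol borate formation), the tert‑butyl ester and the silyl ether in one operation; the primary acetate should survive because its alkyl–O cleavage is slow at or below 0 °C.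

## Compound list

1 | catechol (benzene-1,2-diol) | Oc1ccccc1O | starting material
2 | 1,2-dimethoxybenzene | COc1ccccc1OC | intermediate
3 | N-methoxy-N-methylacetamide | CC(=O)N(C)OC | starting material
4 | (2,3-dimethoxyphenyl)lithium | [Li]c1cccc(OC)c1OC | intermediate
5 | 1-(2,3-dimethoxyphenyl)ethan-1-one | CC(=O)c1cccc(OC)c1OC | intermediate
6 | 3-bromopropanoic acid | OC(=O)CCBr | starting material
7 | (2-carboxyethyl)triphenylphosphonium bromide | [Br-].OC(=O)CC[P+](c1ccccc1)(c1ccccc1)c1ccccc1 | intermediate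
8 | sodium 3-(triphenylphosphoranylidene)propanoate (ylide) | [Na+].[O-]C(=O)CC=P(c1ccccc1)(c1ccccc1)c1ccccc1 | intermediate
9 | (E)-4-(2,3-dimethoxyphenyl)pent-3-enoic acid | COc1cccc(/C(C)=C/CC(=O)O)c1OC | intermediate
10 | (R)-4-(2,3-dimethoxyphenyl)pentanoic acid | C[C@H](CCC(=O)O)c1cccc(OC)c1OC | intermediate
11 | (R)-5,6-dimethoxy-4-methyl-3,4-dihydronaphthalen-1(2H)-one | C[C@@H]1CCC(=O)c2ccc(OC)c(OC)c12 | intermediate
12 | (R)-7-bromo-5,6-dimethoxy-4-methyl-3,4-dihydronaphthalen-1(2H)-one | C[C@@H]1CCC(=O)c2cc(Br)c(OC)c(OC)c12 | intermediate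
13 | (4R)-7-bromo-5,6-dimethoxy-4-methyl-1,2,3,4-tetrahydronaphthalen-1-ol (both C1 epimers) | C[C@@H]1CCC(O)c2cc(Br)c(OC)c(OC)c12 | intermediate
14 | (R)-6-bromo-7,8-dimethoxy-1-methyl-1,2-dihydronaphthalene | C[C@@H]1CC=Cc2cc(Br)c(OC)c(OC)c12 | intermediate
15 | [(5R)-3,4-dimethoxy-5-methyl-5,6-dihydronaphthalen-2-yl]lithium | C[C@@H]1CC=Cc2cc([Li])c(OC)c(OC)c12 | intermediate
16 | tert-butyl (R)-3,4-dimethoxy-5-methyl-5,6-dihydronaphthalene-2-carboxylate | C[C@@H]1CC=Cc2cc(C(=O)OC(C)(C)C)c(OC)c(OC)c12 | intermediate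
17 | tert-butyl (5R,8R)-3,4-dimethoxy-5-methyl-8-(4,4,5,5-tetramethyl-1,3,2-dioxaborolan-2-yl)-5,6,7,8-tetrahydronaphthalene-2-carboxylate | C[C@@H]1CC[C@@H](B3OC(C)(C)C(C)(C)O3)c2cc(C(=O)OC(C)(C)C)c(OC)c(OC)c12 | intermediate
18 | methyl (R)-3-hydroxy-2-methylpropanoate | COC(=O)[C@H](C)CO | starting material
19 | methyl (R)-3-[(tert-butyldimethylsilyl)oxy]-2-methylpropanoate | COC(=O)[C@H](C)CO[Si](C)(C)C(C)(C)C | intermediate
20 | (S)-3-[(tert-butyldimethylsilyl)oxy]-2-methylpropan-1-ol | OC[C@H](C)CO[Si](C)(C)C(C)(C)C | intermediate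
21 | (R)-tert-butyl(3-iodo-2-methylpropoxy)dimethylsilane | IC[C@H](C)CO[Si](C)(C)C(C)(C)C | intermediate
22 | (S)-tert-butyldimethyl[(2-methylhex-5-en-1-yl)oxy]silane | C=CCC[C@H](C)CO[Si](C)(C)C(C)(C)C | intermediate
23 | 9-[(5S)-6-[(tert-butyldimethylsilyl)oxy]-5-methylhexyl]-9-borabicyclo[3.3.1]nonane | CC(C)(C)[Si](C)(C)OC[C@@H](C)CCCCB1C2CCCC1CCC2 | intermediate
24 | (S)-6-[(tert-butyldimethylsilyl)oxy]-5-methylhexan-1-ol | OCCCC[C@H](C)CO[Si](C)(C)C(C)(C)C | intermediate
25 | (S)-6-[(tert-butyldimethylsilyl)oxy]-5-methylhexyl 2,4,6-triisopropylbenzoate | CC(C)c1cc(C(C)C)c(C(=O)OCCCC[C@H](C)CO[Si](C)(C)C(C)(C)C)c(C(C)C)c1 | intermediate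
26 | (1R,5S)-6-[(tert-butyldimethylsilyl)oxy]-1-lithio-5-methylhexyl 2,4,6-triisopropylbenzoate ((+)-sparteine complex) | CC(C)c1cc(C(C)C)c(C(=O)O[C@H]([Li])CCC[C@H](C)CO[Si](C)(C)C(C)(C)C)c(C(C)C)c1 | intermediate
27 | lithium boronate (ate) complex of 26 and 17 | [Li+].CC(C)c1cc(C(C)C)c(C(=O)O[C@@H](CCC[C@H](C)CO[Si](C)(C)C(C)(C)C)[B-]2(OC(C)(C)C(C)(C)O2)[C@@H]3CC[C@@H](C)c4c3cc(C(=O)OC(C)(C)C)c(OC)c4OC)c(C(C)C)c1 | intermediate
28 | tert-butyl (5R,8S)-8-[(1S,5S)-6-[(tert-butyldimethylsilyl)oxy]-5-methyl-1-(4,4,5,5-tetramethyl-1,3,2-dioxaborolan-2-yl)hexyl]-3,4-dimethoxy-5-methyl-5,6,7,8-tetrahydronaphthalene-2-carboxylate | CC1(C)OB(OC1(C)C)[C@@H](CCC[C@H](C)CO[Si](C)(C)C(C)(C)C)[C@@H]2CC[C@@H](C)c3c2cc(C(=O)OC(C)(C)C)c(OC)c3OC | intermediate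
29 | tert-butyl (5R,8S)-8-[(2S,6S)-7-[(tert-butyldimethylsilyl)oxy]-6-methyl-1-(4,4,5,5-tetramethyl-1,3,2-dioxaborolan-2-yl)heptan-2-yl]-3,4-dimethoxy-5-methyl-5,6,7,8-tetrahydronaphthalene-2-carboxylate | CC1(C)OB(OC1(C)C)C[C@@H](CCC[C@H](C)CO[Si](C)(C)C(C)(C)C)[C@@H]2CC[C@@H](C)c3c2cc(C(=O)OC(C)(C)C)c(OC)c3OC | intermediate
30 | tert-butyl (5R,8S)-8-[(2S,6S)-7-[(tert-butyldimethylsilyl)oxy]-1-hydroxy-6-methylheptan-2-yl]-3,4-dimethoxy-5-methyl-5,6,7,8-tetrahydronaphthalene-2-carboxylate | OC[C@@H](CCC[C@H](C)CO[Si](C)(C)C(C)(C)C)[C@@H]1CC[C@@H](C)c2c1cc(C(=O)OC(C)(C)C)c(OC)c2OC | intermediate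
31 | tert-butyl (5R,8S)-8-[(2S,6S)-1-acetoxy-7-[(tert-butyldimethylsilyl)oxy]-6-methylheptan-2-yl]-3,4-dimethoxy-5-methyl-5,6,7,8-tetrahydronaphthalene-2-carboxylate | CC(=O)OC[C@@H](CCC[C@H](C)CO[Si](C)(C)C(C)(C)C)[C@@H]1CC[C@@H](C)c2c1cc(C(=O)OC(C)(C)C)c(OC)c2OC | intermediate
32 | (5R,8S)-8-[(2S,6S)-1-acetoxy-7-hydroxy-6-methylheptan-2-yl]-3,4-dihydroxy-5-methyl-5,6,7,8-tetrahydronaphthalene-2-carboxylic acid | CC(=O)OC[C@@H](CCC[C@H](C)CO)[C@@H]1CC[C@@H](C)c2c1cc(C(=O)O)c(O)c2O | target

## Step count and risks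

Total step count: 20. Longest linear sequence: 13 steps (1, 2, 4–10, 17–20, from catechol).

Three steps most likely to fail:

**Step 7 (site of bromination).** Attack at C8 (para to the twisted C5 methoxy group) or α‑bromination of the ketone could compete with the wanted C7 bromination. Fallback, setting out from 11 and returning at 16: the carboxyl is placed by directed ortho‑metalation instead of electrophilic substitution, since C7 is the only position ortho to a methoxy group. Ketone 11 is reduced with NaBH4 to (4R)-5,6-dimethoxy-4-methyl-1,2,3,4-tetrahydronaphthalen-1-ol F1. This is silylated (i-Pr3SiOTf, 2,6-lutidine) to the triisopropylsilyl ether F2, whose bulky silyloxy group does not direct lithiation. Treatment with s-BuLi/TMEDA (THF, −78 → −30 °C) and Boc2O gives the tert-butyl ester silyl ether F3. Bu4NF frees the benzylic hydroxy ester F4, and mesylation/elimination (MsCl, Et3N, then DBU) gives 16.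

**Step 17 (fragment union).** The sparteine‑bound carbenoid may add too slowly to the hindered secondary benzylic boronate, or the boronate complex may revert and erode the stereochemistry. Fallback, setting out from 25 and returning at 28: the carbenoid is made by a different elementary step. 25 is lithiated as before and quenched with Me3SnCl to give the isolable α‑stannyl benzoate (1R,5S)-6-[(tert-butyldimethylsilyl)oxy]-5-methyl-1-(trimethylstannyl)hexyl 2,4,6-triisopropylbenzoate F5, which is purified and its enantiomeric purity checked. Tin–lithium exchange (n-BuLi, Et2O, −78 °C, retention) then gives the diamine‑free, much less hindered lithiated benzoate, which is combined with 17 and warmed to give 28.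

**Step 20 (global deprotection).** BBr3 may partly cleave the acetate or convert the liberated primary alcohol into a bromide. Fallback, setting out from 12 and returning at 32: the phenol protection is exchanged for acid‑labile groups while the substrate is still a robust ketone.
- 12 is demethylated (BBr3, CH2Cl2) to (R)-7-bromo-5,6-dihydroxy-4-methyl-3,4-dihydronaphthalen-1(2H)-one F6 and re‑protected (MOMCl, i-Pr2NEt) as the bis(methoxymethyl) ether F7.
- NaBH4 gives the bis(methoxymethoxy) tetralol F8, and base‑mediated elimination (MsCl, Et3N, then DBU) gives the bis(methoxymethoxy) dihydronaphthalene bromide F9.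
- Bromine–lithium exchange and Boc2O give the tert-butyl ester F10, and copper hydride hydroboration as in step 10 gives the benzylic boronate F11.
- Union with 25 as in step 17 gives the secondary boronic ester F12; ClCH2Li insertion gives the homologated boronate F13, and oxidation gives the primary alcohol F14.
- Acetylation gives the acetate F15, and TFA/CH2Cl2/H2O (0 °C → rt) removes both methoxymethyl ethers, the tert-butyl ester and the silyl ether without touching the acetate, giving 32.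

## Further compounds

F1 | step 7 | (4R)-5,6-dimethoxy-4-methyl-1,2,3,4-tetrahydronaphthalen-1-ol (both C1 epimers) | C[C@@H]1CCC(O)c2ccc(OC)c(OC)c12
F2 | step 7 | {[(4R)-5,6-dimethoxy-4-methyl-1,2,3,4-tetrahydronaphthalen-1-yl]oxy}tri(propan-2-yl)silane | C[C@@H]1CCC(O[Si](C(C)C)(C(C)C)C(C)C)c2ccc(OC)c(OC)c12
F3 | step 7 | tert-butyl (5R)-3,4-dimethoxy-5-methyl-8-{[tri(propan-2-yl)silyl]oxy}-5,6,7,8-tetrahydronaphthalene-2-carboxylate | C[C@@H]1CCC(O[Si](C(C)C)(C(C)C)C(C)C)c2cc(C(=O)OC(C)(C)C)c(OC)c(OC)c12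
F4 | step 7 | tert-butyl (5R)-8-hydroxy-3,4-dimethoxy-5-methyl-5,6,7,8-tetrahydronaphthalene-2-carboxylate | C[C@@H]1CCC(O)c2cc(C(=O)OC(C)(C)C)c(OC)c(OC)c12
F5 | step 17 | (1R,5S)-6-[(tert-butyldimethylsilyl)oxy]-5-methyl-1-(trimethylstannyl)hexyl 2,4,6-triisopropylbenzoate | CC(C)c1cc(C(C)C)c(C(=O)O[C@H]([Sn](C)(C)C)CCC[C@H](C)CO[Si](C)(C)C(C)(C)C)c(C(C)C)c1
F6 | step 20 | (R)-7-bromo-5,6-dihydroxy-4-methyl-3,4-dihydronaphthalen-1(2H)-one | C[C@@H]1CCC(=O)c2cc(Br)c(O)c(O)c12
F7 | step 20 | (R)-7-bromo-5,6-bis(methoxymethoxy)-4-methyl-3,4-dihydronaphthalen-1(2H)-one | C[C@@H]1CCC(=O)c2cc(Br)c(OCOC)c(OCOC)c12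
F8 | step 20 | (4R)-7-bromo-5,6-bis(methoxymethoxy)-4-methyl-1,2,3,4-tetrahydronaphthalen-1-ol (both C1 epimers) | C[C@@H]1CCC(O)c2cc(Br)c(OCOC)c(OCOC)c12
F9 | step 20 | (R)-6-bromo-7,8-bis(methoxymethoxy)-1-methyl-1,2-dihydronaphthalene | C[C@@H]1CC=Cc2cc(Br)c(OCOC)c(OCOC)c12
F10 | step 20 | tert-butyl (R)-3,4-bis(methoxymethoxy)-5-methyl-5,6-dihydronaphthalene-2-carboxylate | C[C@@H]1CC=Cc2cc(C(=O)OC(C)(C)C)c(OCOC)c(OCOC)c12
F11 | step 20 | tert-butyl (5R,8R)-3,4-bis(methoxymethoxy)-5-methyl-8-(4,4,5,5-tetramethyl-1,3,2-dioxaborolan-2-yl)-5,6,7,8-tetrahydronaphthalene-2-carboxylate | C[C@@H]1CC[C@@H](B3OC(C)(C)C(C)(C)O3)c2cc(C(=O)OC(C)(C)C)c(OCOC)c(OCOC)c12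
F12 | step 20 | tert-butyl (5R,8S)-8-[(1S,5S)-6-[(tert-butyldimethylsilyl)oxy]-5-methyl-1-(4,4,5,5-tetramethyl-1,3,2-dioxaborolan-2-yl)hexyl]-3,4-bis(methoxymethoxy)-5-methyl-5,6,7,8-tetrahydronaphthalene-2-carboxylate | CC1(C)OB(OC1(C)C)[C@@H](CCC[C@H](C)CO[Si](C)(C)C(C)(C)C)[C@@H]2CC[C@@H](C)c3c2cc(C(=O)OC(C)(C)C)c(OCOC)c3OCOC
F13 | step 20 | tert-butyl (5R,8S)-8-[(2S,6S)-7-[(tert-butyldimethylsilyl)oxy]-6-methyl-1-(4,4,5,5-tetramethyl-1,3,2-dioxaborolan-2-yl)heptan-2-yl]-3,4-bis(methoxymethoxy)-5-methyl-5,6,7,8-tetrahydronaphthalene-2-carboxylate | CC1(C)OB(OC1(C)C)C[C@@H](CCC[C@H](C)CO[Si](C)(C)C(C)(C)C)[C@@H]2CC[C@@H](C)c3c2cc(C(=O)OC(C)(C)C)c(OCOC)c3OCOC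
F14 | step 20 | tert-butyl (5R,8S)-8-[(2S,6S)-7-[(tert-butyldimethylsilyl)oxy]-1-hydroxy-6-methylheptan-2-yl]-3,4-bis(methoxymethoxy)-5-methyl-5,6,7,8-tetrahydronaphthalene-2-carboxylate | OC[C@@H](CCC[C@H](C)CO[Si](C)(C)C(C)(C)C)[C@@H]1CC[C@@H](C)c2c1cc(C(=O)OC(C)(C)C)c(OCOC)c2OCOC
F15 | step 20 | tert-butyl (5R,8S)-8-[(2S,6S)-1-acetoxy-7-[(tert-butyldimethylsilyl)oxy]-6-methylheptan-2-yl]-3,4-bis(methoxymethoxy)-5-methyl-5,6,7,8-tetrahydronaphthalene-2-carboxylate | CC(=O)OC[C@@H](CCC[C@H](C)CO[Si](C)(C)C(C)(C)C)[C@@H]1CC[C@@H](C)c2c1cc(C(=O)OC(C)(C)C)c(OCOC)c2OCOC
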